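**Strategy.** Everything rests on cutting the aryl ether bond O1–C8a between ring C and ring A of the flavanone. C8a is an sp2 carbon ortho to the C4 acyl group, so a palladium-catalysed intramolecular O-arylation of an open-chain (S)-β-hydroxy ketone bearing bromine at C8a closes the pyranone ring in one operation without touching C2. That stereocentre is set earlier in the sequence by asymmetric epoxidation of a chalcone and reductive epoxide opening, so the racemisation-prone oxa-Michael closure is avoided. The precursor is the formal aldol adduct of 2,4-bis(benzyloxy)-6-bromoacetophenone and a (2R,3S)-dihydrobenzofuran-5-carbaldehyde, itself built by enantioselective rhodium-carbenoid C–H insertion.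

Key step: step 14

Numbering used: flavanone O1, C2, C3, C4, C4a, C5 to C8, C8a (rings A and C); dihydrobenzofuran O1, C2, C3, C3a, C4 to C7, C7a.

Assumption: Rh2(S-PTTL)4 is taken to deliver the (2R,3S)-cis insertion product in step 4; if its sense of induction is the opposite, Rh2(R-PTTL)4 is used instead.

**Route**

Step 1
Reactants: 1 3-(benzyloxy)-4-hydroxybenzaldehyde
Product: 2 3-(benzyloxy)-4-hydroxy-5-iodobenzaldehyde
Conditions: NIS, TFA (cat.), MeCN, rt
Reagents that add atoms: N-iodosuccinimide, O=C1CCC(=O)N1I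
Why: Electrophilic aromatic iodination, in which the free phenol directs to its only open ortho position (para is occupied by the formyl group), as in the iodination of vanillin; no stereocentre.

Step 2
Reactants: 2 3-(benzyloxy)-4-hydroxy-5-iodobenzaldehyde; 3 [4-(benzyloxy)-3-methoxyphenyl]methanol
Product: 4 3-(benzyloxy)-4-{[4-(benzyloxy)-3-methoxyphenyl]methoxy}-5-iodobenzaldehyde
Conditions: PPh3, DIAD, THF, 0 °C to rt
Reagents that add atoms: none
Why: Mitsunobu etherification, in which the acidic, formyl-activated phenol is alkylated by the phosphonium-activated primary benzylic alcohol, installing the later C–H insertion site without a separate halide step.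

Step 3
Reactants: 4 3-(benzyloxy)-4-{[4-(benzyloxy)-3-methoxyphenyl]methoxy}-5-iodobenzaldehyde; 5 ethyl diazoacetate
Product: 6 ethyl 2-[3-(benzyloxy)-2-{[4-(benzyloxy)-3-methoxyphenyl]methoxy}-5-formylphenyl]-2-diazoacetate
Conditions: Pd(PPh3)4 (5 mol%), Ag2CO3 (0.5 equiv), Et3N, toluene, rt
Reagents that add atoms: none
Why: Palladium-catalysed cross-coupling of an aryl iodide with a diazoacetate (oxidative addition of zerovalent palladium, base-assisted palladation of the diazo C–H bond, reductive elimination), which keeps the diazo group and leaves aldehyde and ethers untouched at room temperature.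

Step 4
Reactants: 6 ethyl 2-[3-(benzyloxy)-2-{[4-(benzyloxy)-3-methoxyphenyl]methoxy}-5-formylphenyl]-2-diazoacetate
Product: 7 ethyl (2R,3S)-7-(benzyloxy)-2-[4-(benzyloxy)-3-methoxyphenyl]-5-formyl-2,3-dihydro-1-benzofuran-3-carboxylate (2,3-cis)
Conditions: Rh2(S-PTTL)4 (1 mol%; PTTL = N-phthaloyl-tert-leucinate), toluene (0.02 M), −60 °C
Reagents that add atoms: none
Why: Enantioselective intramolecular 1,5-C–H insertion of a donor/acceptor rhodium carbenoid into the benzylic ether C–H bond, in which the chiral carboxylate ligands set C2 as R and the concerted, kinetically controlled insertion places aryl and ester cis (C3 S), while dilution and low temperature disfavour bimolecular capture of the carbenoid by the formyl oxygen.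

Step 5
Reactants: 7 ethyl (2R,3S)-7-(benzyloxy)-2-[4-(benzyloxy)-3-methoxyphenyl]-5-formyl-2,3-dihydro-1-benzofuran-3-carboxylate
Product: 9 ethyl (2R,3R)-7-(benzyloxy)-2-[4-(benzyloxy)-3-methoxyphenyl]-5-(hydroxymethyl)-2,3-dihydro-1-benzofuran-3-carboxylate (2,3-trans), via cis hydroxymethyl ester 8 (not isolated)
Conditions: NaBH4, EtOH/THF, 0 °C; then NaOEt, rt
Reagents that add atoms: none
Why: Chemoselective borohydride reduction of the aldehyde first removes the para acceptor that would make the ring oxygen a leaving group for E1cB opening, and ethoxide then epimerises the ester-bearing benzylic C3 by enolate protonation to the thermodynamically favoured 2,3-trans isomer (C3 R) while C2 is untouched.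

Step 6
Reactants: 9 ethyl (2R,3R)-7-(benzyloxy)-2-[4-(benzyloxy)-3-methoxyphenyl]-5-(hydroxymethyl)-2,3-dihydro-1-benzofuran-3-carboxylate
Product: 10 {(2R,3S)-7-(benzyloxy)-2-[4-(benzyloxy)-3-methoxyphenyl]-2,3-dihydro-1-benzofuran-3,5-diyl}dimethanol
Conditions: LiAlH4, THF, 0 °C
Reagents that add atoms: none
Why: Hydride reduction of the ester to the primary alcohol, which affects no stereocentre (the C3 descriptor becomes S only through the priority change).

Step 7
Reactants: 10 {(2R,3S)-7-(benzyloxy)-2-[4-(benzyloxy)-3-methoxyphenyl]-2,3-dihydro-1-benzofuran-3,5-diyl}dimethanol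
Product: 11 (2R,3S)-7-(benzyloxy)-2-[4-(benzyloxy)-3-methoxyphenyl]-3-(hydroxymethyl)-2,3-dihydro-1-benzofuran-5-carbaldehyde
Conditions: MnO2, CH2Cl2, rt
Reagents that add atoms: none
Why: MnO2 oxidises benzylic alcohols selectively, so only the aryl-CH2OH group should become the aldehyde while the aliphatic primary alcohol remains.

Step 8
Reactants: 11 (2R,3S)-7-(benzyloxy)-2-[4-(benzyloxy)-3-methoxyphenyl]-3-(hydroxymethyl)-2,3-dihydro-1-benzofuran-5-carbaldehyde
Product: 12 (2R,3S)-7-(benzyloxy)-3-[(benzyloxy)methyl]-2-[4-(benzyloxy)-3-methoxyphenyl]-2,3-dihydro-1-benzofuran-5-carbaldehyde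
Conditions: NaH, BnBr, Bu4NI (cat.), THF/DMF, 0 °C
Reagents that add atoms: benzyl bromide, BrCc1ccccc1
Why: Williamson etherification of the primary alkoxide, tolerated by the non-enolisable aldehyde at 0 °C, giving a protecting group that leaves in the final hydrogenolysis.

Step 9
Reactants: 13 5-bromoresorcinol (5-bromobenzene-1,3-diol)
Product: 14 1-(2-bromo-4,6-dihydroxyphenyl)ethanone
Conditions: ZnCl2, AcOH, 140 °C
Reagents that add atoms: acetic acid, CC(=O)O
Why: Nencki reaction (Friedel–Crafts C-acylation of a resorcinol), which should acylate C4, ortho to one hydroxyl and para to the other, placing the acetyl group next to bromine.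

Step 10
Reactants: 14 1-(2-bromo-4,6-dihydroxyphenyl)ethanone
Product: 15 1-[2,4-bis(benzyloxy)-6-bromophenyl]ethanone
Conditions: BnBr, K2CO3, DMF, 70 °C
Reagents that add atoms: benzyl bromide, BrCc1ccccc1
Why: Williamson O-benzylation of both phenols, the hydrogen-bonded ortho hydroxyl requiring the warm DMF conditions.

Step 11
Reactants: 12 (2R,3S)-7-(benzyloxy)-3-[(benzyloxy)methyl]-2-[4-(benzyloxy)-3-methoxyphenyl]-2,3-dihydro-1-benzofuran-5-carbaldehyde; 15 1-[2,4-bis(benzyloxy)-6-bromophenyl]ethanone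
Product: 16 (E)-1-[2,4-bis(benzyloxy)-6-bromophenyl]-3-{(2R,3S)-7-(benzyloxy)-3-[(benzyloxy)methyl]-2-[4-(benzyloxy)-3-methoxyphenyl]-2,3-dihydro-1-benzofuran-5-yl}prop-2-en-1-one
Conditions: KOH, EtOH/THF, rt
Reagents that add atoms: none
Why: Claisen–Schmidt condensation, in which crossed aldol addition of the methyl ketone enolate to the non-enolisable aldehyde and E1cB dehydration give the E-enone.

Step 12
Reactants: 16 the (E)-chalcone
Product: 17 [2,4-bis(benzyloxy)-6-bromophenyl][(2S,3R)-3-{(2R,3S)-7-(benzyloxy)-3-[(benzyloxy)methyl]-2-[4-(benzyloxy)-3-methoxyphenyl]-2,3-dihydro-1-benzofuran-5-yl}oxiran-2-yl]methanone (trans-epoxide)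
Conditions: immobilised poly-D-leucine, urea–H2O2, DBU, THF, rt
Reagents that add atoms: urea–hydrogen peroxide, NC(N)=O.OO
Why: Juliá–Colonna epoxidation (Weitz–Scheffer conjugate addition of hydroperoxide within the helical polypeptide), where poly-D-leucine, the mirror image of the poly-L-leucine that converts chalcone into its (2R,3S)-epoxide, should deliver peroxide to the enone face that gives the (2S,3R)-epoxide.

Step 13
Reactants: 17 the (2S,3R)-epoxy ketone
Product: 18 (3S)-1-[2,4-bis(benzyloxy)-6-bromophenyl]-3-{(2R,3S)-7-(benzyloxy)-3-[(benzyloxy)methyl]-2-[4-(benzyloxy)-3-methoxyphenyl]-2,3-dihydro-1-benzofuran-5-yl}-3-hydroxypropan-1-one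
Conditions: SmI2, THF/MeOH, −90 °C
Reagents that add atoms: none
Why: Single-electron reduction of the ketone by divalent samarium gives a ketyl that cleaves the adjacent Cα–O bond, and protonation of the samarium enolate furnishes the β-hydroxy ketone, so the Cβ–O bond is never broken and the carbinol is S.

Step 14
Reactants: 18 the (3S)-β-hydroxy ketone
Product: 19 (2S)-5,7-bis(benzyloxy)-2-{(2R,3S)-7-(benzyloxy)-3-[(benzyloxy)methyl]-2-[4-(benzyloxy)-3-methoxyphenyl]-2,3-dihydro-1-benzofuran-5-yl}-2,3-dihydro-4H-chromen-4-one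
Conditions: Pd(OAc)2 (5 mol%), 2-(di-tert-butylphosphino)-1,1'-binaphthyl (6 mol%), K3PO4, toluene, 60 °C
Reagents that add atoms: none
Why: Zerovalent palladium, formed in situ from Pd(OAc)2 and the bulky phosphine, inserts into the C8a–Br bond of ring A, the C2 hydroxyl binds and is deprotonated by K3PO4 to give a seven-membered aryl(alkoxo)palladium chelate, and C–O reductive elimination forges O1–C8a. The closest known reaction type is the intramolecular Buchwald–Hartwig etherification of aryl bromides with secondary alcohols, which gives chromans with retention of the carbinol configuration. Ring C is closed as a six-membered ring by reductive elimination from that seven-membered palladacycle, formally a 6-exo attack of the alkoxide oxygen on the ipso carbon held at palladium. No new stereocentre is formed, and C2 keeps its S configuration because neither its C–O nor its C–H bond takes part. The step needs C–O reductive elimination to outrun β-hydride elimination of the benzylic alkoxide and base-induced dehydration or retro-aldol cleavage of the β-hydroxy ketone: the di-tert-butylbiaryl phosphine accelerates reductive elimination, the weak, insoluble base in toluene keeps the enolate concentration low, the ortho acyl group activates and pre-organises the C–Br bond, the only other hydroxyl is masked as a benzyl ether, and ring A carries a single halogen.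

Step 15
Reactants: 19 the pentabenzyl flavanone
Product: 20 silyhermin B, (2S)-5,7-dihydroxy-2-[(2R,3S)-7-hydroxy-2-(4-hydroxy-3-methoxyphenyl)-3-(hydroxymethyl)-2,3-dihydro-1-benzofuran-5-yl]-2,3-dihydro-4H-chromen-4-one
Conditions: H2 (1 atm), palladium on carbon (Pd/C), EtOAc/MeOH, rt
Reagents that add atoms: none
Why: Catalytic hydrogenolysis should cleave the four aryl benzyl ethers and the alkyl benzyl ether, whereas the two cyclic benzylic aryl ethers and the hydrogen-bonded aryl ketone react far more slowly under neutral conditions, so the reaction is stopped when hydrogen uptake ends.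

**Compound list**

1 | 3-(benzyloxy)-4-hydroxybenzaldehyde | O=Cc1ccc(O)c(OCc2ccccc2)c1 | starting material
2 | 3-(benzyloxy)-4-hydroxy-5-iodobenzaldehyde | O=Cc1cc(I)c(O)c(OCc2ccccc2)c1 | intermediate
3 | [4-(benzyloxy)-3-methoxyphenyl]methanol | COc1cc(CO)ccc1OCc1ccccc1 | starting material
4 | 3-(benzyloxy)-4-{[4-(benzyloxy)-3-methoxyphenyl]methoxy}-5-iodobenzaldehyde | COc1cc(COc2c(I)cc(C=O)cc2OCc2ccccc2)ccc1OCc1ccccc1 | intermediate
5 | ethyl diazoacetate | CCOC(=O)C=[N+]=[N-] | starting material
6 | ethyl 2-[3-(benzyloxy)-2-{[4-(benzyloxy)-3-methoxyphenyl]methoxy}-5-formylphenyl]-2-diazoacetate | CCOC(=O)C(=[N+]=[N-])c1cc(C=O)cc(OCc2ccccc2)c1OCc1ccc(OCc2ccccc2)c(OC)c1 | intermediate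
7 | ethyl (2R,3S)-7-(benzyloxy)-2-[4-(benzyloxy)-3-methoxyphenyl]-5-formyl-2,3-dihydro-1-benzofuran-3-carboxylate (cis) | COc1cc([C@@H]2Oc3c(OCc4ccccc4)cc(C=O)cc3[C@@H]2C(=O)OCC)ccc1OCc1ccccc1 | intermediate
8 | ethyl (2R,3S)-7-(benzyloxy)-2-[4-(benzyloxy)-3-methoxyphenyl]-5-(hydroxymethyl)-2,3-dihydro-1-benzofuran-3-carboxylate (cis, not isolated) | COc1cc([C@@H]2Oc3c(OCc4ccccc4)cc(CO)cc3[C@@H]2C(=O)OCC)ccc1OCc1ccccc1 | intermediate
9 | ethyl (2R,3R)-7-(benzyloxy)-2-[4-(benzyloxy)-3-methoxyphenyl]-5-(hydroxymethyl)-2,3-dihydro-1-benzofuran-3-carboxylate (trans) | COc1cc([C@@H]2Oc3c(OCc4ccccc4)cc(CO)cc3[C@H]2C(=O)OCC)ccc1OCc1ccccc1 | intermediate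
10 | {(2R,3S)-7-(benzyloxy)-2-[4-(benzyloxy)-3-methoxyphenyl]-2,3-dihydro-1-benzofuran-3,5-diyl}dimethanol | COc1cc([C@@H]2Oc3c(OCc4ccccc4)cc(CO)cc3[C@H]2CO)ccc1OCc1ccccc1 | intermediate
11 | (2R,3S)-7-(benzyloxy)-2-[4-(benzyloxy)-3-methoxyphenyl]-3-(hydroxymethyl)-2,3-dihydro-1-benzofuran-5-carbaldehyde | COc1cc([C@@H]2Oc3c(OCc4ccccc4)cc(C=O)cc3[C@H]2CO)ccc1OCc1ccccc1 | intermediate
12 | (2R,3S)-7-(benzyloxy)-3-[(benzyloxy)methyl]-2-[4-(benzyloxy)-3-methoxyphenyl]-2,3-dihydro-1-benzofuran-5-carbaldehyde | COc1cc([C@@H]2Oc3c(OCc4ccccc4)cc(C=O)cc3[C@H]2COCc2ccccc2)ccc1OCc1ccccc1 | intermediate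
13 | 5-bromoresorcinol | Oc1cc(O)cc(Br)c1 | starting material
14 | 1-(2-bromo-4,6-dihydroxyphenyl)ethanone | CC(=O)c1c(O)cc(O)cc1Br | intermediate
15 | 1-[2,4-bis(benzyloxy)-6-bromophenyl]ethanone | CC(=O)c1c(Br)cc(OCc2ccccc2)cc1OCc1ccccc1 | intermediate
16 | (E)-1-[2,4-bis(benzyloxy)-6-bromophenyl]-3-{(2R,3S)-7-(benzyloxy)-3-[(benzyloxy)methyl]-2-[4-(benzyloxy)-3-methoxyphenyl]-2,3-dihydro-1-benzofuran-5-yl}prop-2-en-1-one | COc1cc([C@@H]2Oc3c(OCc4ccccc4)cc(/C=C/C(=O)c4c(Br)cc(OCc5ccccc5)cc4OCc4ccccc4)cc3[C@H]2COCc2ccccc2)ccc1OCc1ccccc1 | intermediate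
17 | [2,4-bis(benzyloxy)-6-bromophenyl][(2S,3R)-3-{(2R,3S)-7-(benzyloxy)-3-[(benzyloxy)methyl]-2-[4-(benzyloxy)-3-methoxyphenyl]-2,3-dihydro-1-benzofuran-5-yl}oxiran-2-yl]methanone | COc1cc([C@@H]2Oc3c(OCc4ccccc4)cc([C@H]6O[C@@H]6C(=O)c4c(Br)cc(OCc5ccccc5)cc4OCc4ccccc4)cc3[C@H]2COCc2ccccc2)ccc1OCc1ccccc1 | intermediate
18 | (3S)-1-[2,4-bis(benzyloxy)-6-bromophenyl]-3-{(2R,3S)-7-(benzyloxy)-3-[(benzyloxy)methyl]-2-[4-(benzyloxy)-3-methoxyphenyl]-2,3-dihydro-1-benzofuran-5-yl}-3-hydroxypropan-1-one | COc1cc([C@@H]2Oc3c(OCc4ccccc4)cc([C@@H](O)CC(=O)c4c(Br)cc(OCc5ccccc5)cc4OCc4ccccc4)cc3[C@H]2COCc2ccccc2)ccc1OCc1ccccc1 | intermediate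
19 | (2S)-5,7-bis(benzyloxy)-2-{(2R,3S)-7-(benzyloxy)-3-[(benzyloxy)methyl]-2-[4-(benzyloxy)-3-methoxyphenyl]-2,3-dihydro-1-benzofuran-5-yl}-2,3-dihydro-4H-chromen-4-one | COc1cc([C@@H]2Oc3c(OCc4ccccc4)cc([C@@H]4CC(=O)c5c(OCc6ccccc6)cc(OCc6ccccc6)cc5O4)cc3[C@H]2COCc2ccccc2)ccc1OCc1ccccc1 | intermediate
20 | silyhermin B | COc1cc([C@@H]2Oc3c(O)cc([C@@H]4CC(=O)c5c(O)cc(O)cc5O4)cc3[C@H]2CO)ccc1O | target

**Step count**

Total: 15 steps. Longest linear sequence: 13 steps (steps 1 to 8, then 11 to 15); steps 9 and 10 form the short branch to ketone 15.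

**Steps most likely to fail, with fallbacks**

Step 14 (key step). Under base the β-hydroxy ketone may dehydrate back to chalcone 16 or undergo retro-aldol cleavage, the palladium alkoxide may suffer β-hydride elimination before C–O reductive elimination, and the product may epimerise at C2 by reversible ring opening. The fallback changes the oxidation level of the precursor and the metal. Compound 18 is reduced by hydroxyl-directed anti reduction (Me4NBH(OAc)3, MeCN/AcOH, −30 °C) to the (1S,3S)-1,3-diol F1, which has no enolisable carbonyl. Copper-catalysed Ullmann-type intramolecular O-arylation (CuI, 3,4,7,8-tetramethyl-1,10-phenanthroline, Cs2CO3, toluene, 90 °C) then closes the same O1–C8a bond to give the (2S,4S)-chroman-4-ol F2; the C4 hydroxyl cannot compete because it would close a four-membered ring. Oxidation with Dess–Martin periodinane returns to the route at 19.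

Step 4. Enantiofacial discrimination by the chiral rhodium carboxylate may be insufficient or of the wrong sense on this heavily substituted substrate, and the carbenoid may be intercepted by the formyl oxygen. The fallback replaces asymmetric catalysis by resolution. Compound 6 is cyclised with achiral Rh2(OAc)4 (CH2Cl2, high dilution) to the racemic cis ester, that is 7 together with its enantiomer, the (2S,3R)-cis formyl ester F3. The NaBH4/NaOEt treatment of step 5 then gives, through 8 and its enantiomer, the (2S,3R)-cis hydroxymethyl ester F4, the racemic trans ester, that is 9 together with the (2S,3S)-trans hydroxymethyl ester F5. Preparative chromatography on a chiral stationary phase (amylose tris(3,5-dimethylphenylcarbamate)) delivers 9, where the route resumes.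

Step 12. Peroxide conjugate addition may be slow or poorly face-selective on a chalcone whose ketone is flanked by two ortho substituents and whose β-aryl group is electron-rich. The fallback replaces epoxidation and reductive opening by conjugate borylation. Compound 16 undergoes copper-catalysed asymmetric β-borylation (CuCl, NaOtBu, the ligand (R)-1-[(S)-2-(diphenylphosphino)ferrocenyl]ethyldicyclohexylphosphine or its enantiomer, whichever places boron on the face leading to the 3S product, B2pin2, MeOH, THF) to give the (3S)-β-boryl ketone F6. Its C–B bond is oxidised with retention (NaBO3·4H2O, THF/H2O) to 18, where the route resumes without passing through 17.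

**Further compounds**

F1 | step 14 | (1S,3S)-1-[2,4-bis(benzyloxy)-6-bromophenyl]-3-{(2R,3S)-7-(benzyloxy)-3-[(benzyloxy)methyl]-2-[4-(benzyloxy)-3-methoxyphenyl]-2,3-dihydro-1-benzofuran-5-yl}propane-1,3-diol | COc1cc([C@@H]2Oc3c(OCc4ccccc4)cc([C@@H](O)C[C@H](O)c4c(Br)cc(OCc5ccccc5)cc4OCc4ccccc4)cc3[C@H]2COCc2ccccc2)ccc1OCc1ccccc1
F2 | step 14 | (2S,4S)-5,7-bis(benzyloxy)-2-{(2R,3S)-7-(benzyloxy)-3-[(benzyloxy)methyl]-2-[4-(benzyloxy)-3-methoxyphenyl]-2,3-dihydro-1-benzofuran-5-yl}-3,4-dihydro-2H-chromen-4-ol | COc1cc([C@@H]2Oc3c(OCc4ccccc4)cc([C@@H]4C[C@H](O)c5c(OCc6ccccc6)cc(OCc6ccccc6)cc5O4)cc3[C@H]2COCc2ccccc2)ccc1OCc1ccccc1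
F3 | step 4 | ethyl (2S,3R)-7-(benzyloxy)-2-[4-(benzyloxy)-3-methoxyphenyl]-5-formyl-2,3-dihydro-1-benzofuran-3-carboxylate (cis, enantiomer of 7) | COc1cc([C@H]2Oc3c(OCc4ccccc4)cc(C=O)cc3[C@H]2C(=O)OCC)ccc1OCc1ccccc1
F4 | step 4 | ethyl (2S,3R)-7-(benzyloxy)-2-[4-(benzyloxy)-3-methoxyphenyl]-5-(hydroxymethyl)-2,3-dihydro-1-benzofuran-3-carboxylate (cis, enantiomer of 8) | COc1cc([C@H]2Oc3c(OCc4ccccc4)cc(CO)cc3[C@H]2C(=O)OCC)ccc1OCc1ccccc1
F5 | step 4 | ethyl (2S,3S)-7-(benzyloxy)-2-[4-(benzyloxy)-3-methoxyphenyl]-5-(hydroxymethyl)-2,3-dihydro-1-benzofuran-3-carboxylate (trans, enantiomer of 9) | COc1cc([C@H]2Oc3c(OCc4ccccc4)cc(CO)cc3[C@@H]2C(=O)OCC)ccc1OCc1ccccc1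
F6 | step 12 | (3S)-1-[2,4-bis(benzyloxy)-6-bromophenyl]-3-{(2R,3S)-7-(benzyloxy)-3-[(benzyloxy)methyl]-2-[4-(benzyloxy)-3-methoxyphenyl]-2,3-dihydro-1-benzofuran-5-yl}-3-(4,4,5,5-tetramethyl-1,3,2-dioxaborolan-2-yl)propan-1-one | COc1cc([C@@H]2Oc3c(OCc4ccccc4)cc([C@@H](B6OC(C)(C)C(C)(C)O6)CC(=O)c4c(Br)cc(OCc5ccccc5)cc4OCc4ccccc4)cc3[C@H]2COCc2ccccc2)ccc1OCc1ccccc1
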